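Time divides this flask in two: the feed of L up to 15 min, then standing on to 30 min.

all flasks: L 0.20 M (fed, over 15 min); E 6.5 mM (held)

| charge | Q | remark | time |
|---|---|---|---|
| noon | 0.047 M | run made earlier |  |
| winter | 0.068 M | run made earlier |  |
| midnight | 0.095 M | run made earlier |  |
| blue | 0.0600 M |  | 30 min |
| amber | 0.0900 M |  | 30 min |

| run | time / min | L / % | Z / % |
|---|---|---|---|
| noon | 2.00 | 13 | 0 |
| noon | 5.00 | 28 | 5 |
| noon | 10.0 | 45 | 20 |
| noon | 15.0 | 64 | 41 |
| winter | 1.33 | 8 | 0 |
| winter | 3.00 | 19 | 1 |
| winter | 6.00 | 29 | 9 |
| winter | 15.0 | 62 | 37 |
| midnight | 4.00 | 20 | 5 |
| midnight | 8.00 | 39 | 14 |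
| midnight | 12.0 | 52 | 28 |
| midnight | 15.0 | 57 | 39 |

(readings scatter by 2 percentage points)

- at the start none of X is dissolved
- on the list of suspects stand: E <-> X; L + X -> G + Z; G + Q <-> J; X + G <-> D
- percentages count the whole charge, also what has not yet gone in

- part of the L that has reacted at the end, blue
- part of the L that has reacted at the end, amber
- what raising the concentration of Q from its lowest to its highest value here does to the part of the L that has reacted (changes below 5 percentage points count as none) (no change / it falls / it rises)

Z starts from nothing: the noon run shows 0% at 2.00 min, and none of X is dissolved at the start. Later I read the rate through the specific rate, the part of the L present that turns to Z per minute (the pseudo-first-order constant of L), taken as the rise of Z over the mean of L in the late part of each run: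

noon: 0.0771 /min
winter: 0.0684 /min
midnight: 0.0744 /min

Q rises to twice its lowest value across these runs, yet the values show no order in Q, so I take their mean, 0.0733 /min, as the mean specific rate.

The feed ends with a mean of 61.0% of the L unreacted, so the rate of Z then is 0.0447 /min of the charge. After that, reckoned at the mean specific rate, the fall of L slows the rate by a factor:

factor = exp(mean specific rate × standing time) = 3.00

On this reckoning the rate ends at 0.0149 /min, with 20.3% of the L left, and I reckon 79.7% reacted in both blue and amber. The spread of the three readings carries through: the highest and lowest values of the specific rate leave between 19.2% and 21.9% of the L.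

The forecast gives 77% for blue, 79% for amber and no change, holding that “X appears to sit near a steady level set by E”. My figure for blue is higher than its figure.

The flask gives 80.1% for blue, 80.7% for amber and no change, a change of 0.56 percentage points.

    E ⇌ X, rate k1*(csat - [X]) (kL = 3.96 /min)
    L + X → G + Z (k = 19.7 /M/min)
    G + Q ⇌ J, settled at all times (K = 790 /M)
    X + G ⇌ D, settled at all times (K = 35200 /M)

In blue, X climbs from 0.00313 M at 15.0 min to 0.00464 M at 30.0 min, so the specific rate runs from 0.0617 /min to 0.0914 /min, the curve that my mean of 0.0733 /min replaced over the standing time. Part of the missing conversion lies in the slow uptake of E as X, acting together with the length of the run: faster uptake lifts blue from 80.1% to 93.5%, and 300 min lifts it to 100%. In a flask like blue but with 0.80 M of L, X ends at 0.00114 M, so the specific rate at its end is 0.0225 /min, lower than the 0.0733 /min I carried, and 59.8% of the L is left.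

Readings and results stem from a simulated flask for an exercise; scatter was added.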